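In a one-step world each molecule of starting complex (S) that reacts ends as complex with one exchanged (A), and the quick number you asked for is simply the part of S gone. The flask is not that world: at 90.0 s of the north-east run, which is this same flask followed so far, S has lost 81.8%, more than the 72.2% found as A.

| flask | starting complex | incoming ligand | leaving ligand | remark | time |
|---|---|---|---|---|---|
| north-east | 0.28 M | 0.84 M | 0.28 M | the very flask that is asked about, followed so far |  |
| flask | 0.28 M | 0.840 M | 0.280 M |  | 3.0 min |

north-east run (percent of the starting complex charged)

| time / s | complex with one exchanged / % | complex with three exchanged / % | starting complex / % |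
|---|---|---|---|
| 15.0 | 27.3 | 1.8 | 72.4 |
| 30.0 | 45.9 | 0.3 | 49.8 |
| 50.0 | 60.0 | 4.5 | 35.0 |
| 60.0 | 63.5 | 2.7 | 24.4 |
| 80.0 | 70.3 | 5.0 | 19.5 |
| 90.0 | 72.2 | 6.5 | 18.2 |

(scatter of a reading: 1 percentage point)

- equivalents of incoming ligand to starting complex, everything else as given, that leave most complex with one exchanged at 3.0 min
- the amount of complex with one exchanged then, in percent of the starting complex charged
- the amount of complex with one exchanged with the amounts as given



So a molecule meets a fork: once in A, it can go on. Take the decay of S as a clock, τ = ln(1/S), which reads 1.70 at that reading, and suppose that a molecule in A moves on σ times as often per tick as one in S. The 9.60% already past A, over the 0.886 ticks spent in A (τ less the part of S gone), gives σ = 0.108, the onward ratio, a selectivity factor read from one pair of readings, so it carries their scatter.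

Then A = (S^σ − S)/(1 − σ), which peaks at 76.3% when τ reaches 2.49. Take the clock to run in proportion to incoming ligand (X), which stands near 0.584 M by that reading if each molecule past A has taken two X in all, and, as a rough assumption, hold X there from then on. Then τ reaches 3.10 at 3.0 min, past the peak, so this reckoning expects A near 75.1%, and about 2.55 equivalents for the peak.

The forecast gives 80% as charged and 81% at 2.8 equiv, an optimum “close to the charge as given, perhaps slightly less”. The two part on the height of the peak, the forecast's standing above 76.3%.

The simulated flask gives 71.6%, and 73.9% at 2.32 equiv.

    starting complex + incoming ligand ⇌ leaving ligand + complex with one exchanged (K = 3.80, k = 0.0302 M⁻¹ s⁻¹)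
    complex with one exchanged + incoming ligand ⇌ leaving ligand + complex with two exchanged (K = 0.655, k = 0.00384 M⁻¹ s⁻¹)
    complex with two exchanged + incoming ligand ⇌ leaving ligand + complex with three exchanged (K = 0.270, k = 0.0280 M⁻¹ s⁻¹)
    incoming ligand → decomposition product (k = 6.13 × 10⁻⁶ s⁻¹)
    leaving ligand → by-product carried off (k = 0.290 s⁻¹)

At 3.00 min this flask makes A, each step taken net, at 0.460 of the rate at which it uses A up, so A is falling there. Its S of 4.29% puts the clock at 3.15, and the law gives 75.0% where the flask holds 71.6%. In the neighbouring flask charged with 2.1 M of X, S is 0.0491% at 3.00 min, and the law gives 49.2% where that flask holds 36.2%.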